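**Assumption (one line):** clerodane-type locants are used for the target (C1–C20; C18/C19 = lactone, C13–C16 + O = furan, acetate on O-7), and the drawn configuration is 1R,5S,7R,8S,9S,10R.

## Retrosynthetic overview

1. Rings A and B are closed together in the last step by an intramolecular Diels–Alder reaction (C1–C2 and C5–C10) between a C1=C10 silyl enol ether and a lactone-locked 3-vinylbutenolide; the enol-ether C10–O bond becomes the tertiary alcohol, and C1, C5 and C10 are set here.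
2. The diene is attached at C6 by a nickel cross-electrophile coupling with 3,4-dibromofuran-2(5H)-one, followed by Stille vinylation.
3. Ring C (seven-membered) comes from a vinylogous Dieckmann ring expansion: the lateral carbanion of a 2-methyl-3-furyl ketone opens a γ-lactone, whose C–O bond is released as the C7 oxygen and acetylated.
4. C7, C8 and C9 come from (S)-5-(hydroxymethyl)furan-2(5H)-one by cuprate addition/methylation and a second α-alkylation anti to the C8 methyl.
5. Ring order: chiral lactone → ring C → butenolide diene → rings A + B.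

## Route

Step 1
Reactants: 1 (S)-5-(hydroxymethyl)furan-2(5H)-one
Product: 2 (S)-5-({[tert-butyl(dimethyl)silyl]oxy}methyl)furan-2(5H)-one
Conditions: TBSCl, imidazole, DMF, 0 → 23 °C
Reagents that add atoms: tert-butyldimethylsilyl chloride, CC(C)(C)[Si](C)(C)Cl
Why: Standard silylation of the primary alcohol protects O-6 through the enolate steps; the stereocentre (future C7) is untouched.

Step 2
Reactants: 2 (S)-5-({[tert-butyl(dimethyl)silyl]oxy}methyl)furan-2(5H)-one
Product: 3 (3S,4S,5S)-5-({[tert-butyl(dimethyl)silyl]oxy}methyl)-3,4-dimethyloxolan-2-one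
Conditions: Me2CuLi (from MeLi, CuI), Et2O/THF, −78 °C; then MeI, DMPU, −78 → −20 °C; aq NH4Cl
Reagents that add atoms: lithium dimethylcuprate, [Li+].C[Cu-]C; iodomethane, CI
Why: Tandem cuprate conjugate addition and enolate methylation; the methyl adds anti to the C5 side chain (sets C8) and MeI enters anti to that methyl (the C3 centre is re-enolised in step 4).

Step 3
Reactants: 4 methyl 2-methylfuran-3-carboxylate
Product: 5 2-chloro-1-(2-methylfuran-3-yl)ethan-1-one
Conditions: ClCH2I, MeLi·LiBr, THF/Et2O, −78 °C; AcOH quench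
Reagents that add atoms: chloroiodomethane, ClCI
Why: Chloromethyllithium adds to the ester and the tetrahedral adduct survives at −78 °C, so quenching gives the chloromethyl ketone (carbenoid homologation of an ester).

Step 4
Reactants: 3 (3S,4S,5S)-5-({[tert-butyl(dimethyl)silyl]oxy}methyl)-3,4-dimethyloxolan-2-one; 5 2-chloro-1-(2-methylfuran-3-yl)ethan-1-one
Product: 6 (3S,4S,5S)-5-({[tert-butyl(dimethyl)silyl]oxy}methyl)-3,4-dimethyl-3-[2-(2-methylfuran-3-yl)-2-oxoethyl]oxolan-2-one
Conditions: LiN(iPr)2, THF, −78 °C; then 5, NaI (10 mol %), DMPU, −78 → −30 °C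
Reagents that add atoms: none
Why: Lactone enolate alkylation with an α-halo ketone; the electrophile enters anti to the adjacent C4 methyl, which fixes the quaternary centre (future C9) with its methyl cis to the C8 methyl.

Step 5
Reactants: 6 (3S,4S,5S)-5-({[tert-butyl(dimethyl)silyl]oxy}methyl)-3,4-dimethyl-3-[2-(2-methylfuran-3-yl)-2-oxoethyl]oxolan-2-one
Product: 8 (2S,3S)-1-{[tert-butyl(dimethyl)silyl]oxy}-3-[(6S)-6-methyl-4,7-dioxo-5,6,7,8-tetrahydro-4H-cyclohepta[b]furan-6-yl]butan-2-yl acetate, via hydroxy dione 7 (not isolated)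
Conditions: KN(SiMe3)2 (2.5 equiv), THF, −78 → 0 °C; AcOH; then Ac2O, pyridine, DMAP (cat.), 23 °C
Reagents that add atoms: acetic anhydride, CC(=O)OC(C)=O
Why: Vinylogous Dieckmann condensation: under equilibrating base the furan-methyl (γ) carbanion attacks the lactone carbonyl (7-membered ring, driven by the acidic product), the lactone oxygen is released at C7 and is acetylated; no stereocentre is touched.

Step 6
Reactants: 8 (2S,3S)-1-{[tert-butyl(dimethyl)silyl]oxy}-3-[(6S)-6-methyl-4,7-dioxo-5,6,7,8-tetrahydro-4H-cyclohepta[b]furan-6-yl]butan-2-yl acetate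
Product: 9 (2S,3S)-1-bromo-3-[(6S)-6-methyl-4,7-dioxo-5,6,7,8-tetrahydro-4H-cyclohepta[b]furan-6-yl]butan-2-yl acetate
Conditions: Ph3PBr2, CH2Cl2, 0 → 23 °C
Reagents that add atoms: dibromotriphenylphosphorane, BrP(Br)(c1ccccc1)(c1ccccc1)c1ccccc1
Why: Direct conversion of a primary silyl ether into the bromide with the phosphorane (Appel-type); the secondary acetate and C7 are not involved.

Step 7
Reactants: 9 (2S,3S)-1-bromo-3-[(6S)-6-methyl-4,7-dioxo-5,6,7,8-tetrahydro-4H-cyclohepta[b]furan-6-yl]butan-2-yl acetate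
Product: 10 (2S,3S)-1-bromo-3-{(6S)-6-methyl-4-oxo-7-[(triethylsilyl)oxy]-5,6-dihydro-4H-cyclohepta[b]furan-6-yl}butan-2-yl acetate
Conditions: Et3SiOTf (1.1 equiv), Et3N, CH2Cl2, −78 → 0 °C
Reagents that add atoms: triethylsilyl trifluoromethanesulfonate, CC[Si](CC)(CC)OS(=O)(=O)C(F)(F)F
Why: Soft enolisation/silylation at the most acidic site (C8–H2 between furan and ketone; the other α-carbon of that ketone is quaternary) gives the furan-conjugated C7=C8 enol ether and masks this position before the butenolide is introduced.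

Step 8
Reactants: 10 (2S,3S)-1-bromo-3-{(6S)-6-methyl-4-oxo-7-[(triethylsilyl)oxy]-5,6-dihydro-4H-cyclohepta[b]furan-6-yl}butan-2-yl acetate; 11 3,4-dibromofuran-2(5H)-one
Product: 12 (2R,3S)-1-(4-bromo-5-oxo-2,5-dihydrofuran-3-yl)-3-{(6S)-6-methyl-4-oxo-7-[(triethylsilyl)oxy]-5,6-dihydro-4H-cyclohepta[b]furan-6-yl}butan-2-yl acetate
Conditions: NiBr2(MeOCH2CH2OMe) (10 mol %), 4,4′-di-tert-butyl-2,2′-bipyridine (10 mol %), Mn powder (2 equiv), NaI (25 mol %), 11 (2 equiv), DMA, 25 °C
Reagents that add atoms: none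
Why: Nickel-catalysed reductive cross-electrophile coupling of a primary alkyl bromide with the more reactive β-C–Br bond of the dibromobutenolide; the radical pathway avoids a β-acetoxy organometallic that would eliminate.

Step 9
Reactants: 12 (2R,3S)-1-(4-bromo-5-oxo-2,5-dihydrofuran-3-yl)-3-{(6S)-6-methyl-4-oxo-7-[(triethylsilyl)oxy]-5,6-dihydro-4H-cyclohepta[b]furan-6-yl}butan-2-yl acetate
Product: 13 (2R,3S)-1-(4-ethenyl-5-oxo-2,5-dihydrofuran-3-yl)-3-{(6S)-6-methyl-4-oxo-7-[(triethylsilyl)oxy]-5,6-dihydro-4H-cyclohepta[b]furan-6-yl}butan-2-yl acetate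
Conditions: Bu3SnCH=CH2, Pd2(dba)3 (5 mol %), AsPh3 (20 mol %), CuI (10 mol %), NMP, 40 °C
Reagents that add atoms: tributyl(vinyl)stannane, C=C[Sn](CCCC)(CCCC)CCCC
Why: Stille coupling of the α-bromobutenolide under neutral conditions installs the vinyl group and completes the 3-vinylbutenolide diene.

Step 10
Reactants: 13 (2R,3S)-1-(4-ethenyl-5-oxo-2,5-dihydrofuran-3-yl)-3-{(6S)-6-methyl-4-oxo-7-[(triethylsilyl)oxy]-5,6-dihydro-4H-cyclohepta[b]furan-6-yl}butan-2-yl acetate
Product: 15 (1R,5S,7R,8S,9S,10R)-7-acetoxy-15,16-epoxy-10-hydroxy-12-oxo-1,16-cyclocleroda-3,13(16),14-trien-18,19-olide, via cycloadduct silyl ether 14 (not isolated)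
Conditions: PhMe (0.005 M), BHT, 170 °C, sealed tube; then HF·pyridine, THF, 0 → 23 °C
Reagents that add atoms: none
Why: Proposed new method: thermal inverse-electron-demand intramolecular Diels–Alder reaction of a furan-conjugated, fully substituted silyl enol ether with a 3-vinylbutenolide, forming C1–C2 and the C5–C10 bond between two fully substituted carbons — the lactone-locked (Z)-diene carries the tether on its inside position, so only the cis-fused transition state is reachable (C19 and O-10 syn), the ring-locked enol ether puts H-1 syn to O-10, and the C9 quaternary centre directs C5 to the face of its own side chain; closest known reaction types are the cis-selective intramolecular Diels–Alder reactions of (Z)-1,7,9-decatrienes and Diels–Alder reactions of silyl enol ethers with 2-alkoxycarbonyl dienes; HF·pyridine then cleaves the tertiary silyl ether.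

## Compound list

1 | (S)-5-(hydroxymethyl)furan-2(5H)-one | OC[C@H]1OC(=O)C=C1 | starting material
2 | (S)-5-({[tert-butyl(dimethyl)silyl]oxy}methyl)furan-2(5H)-one | CC(C)(C)[Si](C)(C)OC[C@H]1OC(=O)C=C1 | intermediate
3 | (3S,4S,5S)-5-({[tert-butyl(dimethyl)silyl]oxy}methyl)-3,4-dimethyloxolan-2-one | O=C1O[C@H](CO[Si](C)(C)C(C)(C)C)[C@@H](C)[C@@H]1C | intermediate
4 | methyl 2-methylfuran-3-carboxylate | COC(=O)c1ccoc1C | starting material
5 | 2-chloro-1-(2-methylfuran-3-yl)ethan-1-one | Cc1occc1C(=O)CCl | intermediate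
6 | (3S,4S,5S)-5-({[tert-butyl(dimethyl)silyl]oxy}methyl)-3,4-dimethyl-3-[2-(2-methylfuran-3-yl)-2-oxoethyl]oxolan-2-one | O=C1O[C@H](CO[Si](C)(C)C(C)(C)C)[C@@H](C)[C@]1(C)CC(=O)c1ccoc1C | intermediate
7 | (6S)-6-[(2S,3S)-4-{[tert-butyl(dimethyl)silyl]oxy}-3-hydroxybutan-2-yl]-6-methyl-5,6-dihydro-4H-cyclohepta[b]furan-4,7(8H)-dione | O[C@H](CO[Si](C)(C)C(C)(C)C)[C@@H](C)[C@]1(C)CC(=O)c2ccoc2CC1=O | intermediate
8 | (2S,3S)-1-{[tert-butyl(dimethyl)silyl]oxy}-3-[(6S)-6-methyl-4,7-dioxo-5,6,7,8-tetrahydro-4H-cyclohepta[b]furan-6-yl]butan-2-yl acetate | CC(=O)O[C@H](CO[Si](C)(C)C(C)(C)C)[C@@H](C)[C@]1(C)CC(=O)c2ccoc2CC1=O | intermediate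
9 | (2S,3S)-1-bromo-3-[(6S)-6-methyl-4,7-dioxo-5,6,7,8-tetrahydro-4H-cyclohepta[b]furan-6-yl]butan-2-yl acetate | CC(=O)O[C@H](CBr)[C@@H](C)[C@]1(C)CC(=O)c2ccoc2CC1=O | intermediate
10 | (2S,3S)-1-bromo-3-{(6S)-6-methyl-4-oxo-7-[(triethylsilyl)oxy]-5,6-dihydro-4H-cyclohepta[b]furan-6-yl}butan-2-yl acetate | CC(=O)O[C@H](CBr)[C@@H](C)[C@]1(C)CC(=O)c2ccoc2C=C1O[Si](CC)(CC)CC | intermediate
11 | 3,4-dibromofuran-2(5H)-one | O=C1OCC(Br)=C1Br | starting material
12 | (2R,3S)-1-(4-bromo-5-oxo-2,5-dihydrofuran-3-yl)-3-{(6S)-6-methyl-4-oxo-7-[(triethylsilyl)oxy]-5,6-dihydro-4H-cyclohepta[b]furan-6-yl}butan-2-yl acetate | CC(=O)O[C@H](CC1=C(Br)C(=O)OC1)[C@@H](C)[C@]1(C)CC(=O)c2ccoc2C=C1O[Si](CC)(CC)CC | intermediate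
13 | (2R,3S)-1-(4-ethenyl-5-oxo-2,5-dihydrofuran-3-yl)-3-{(6S)-6-methyl-4-oxo-7-[(triethylsilyl)oxy]-5,6-dihydro-4H-cyclohepta[b]furan-6-yl}butan-2-yl acetate | CC(=O)O[C@H](CC1=C(C=C)C(=O)OC1)[C@@H](C)[C@]1(C)CC(=O)c2ccoc2C=C1O[Si](CC)(CC)CC | intermediate
14 | 10-O-triethylsilyl ether of 15 (cycloadduct) | CC(=O)O[C@@H]1C[C@@]23COC(=O)C2=CC[C@H]2c4occc4C(=O)C[C@@](C)([C@@H]1C)[C@]23O[Si](CC)(CC)CC | intermediate
15 | (1R,5S,7R,8S,9S,10R)-7-acetoxy-15,16-epoxy-10-hydroxy-12-oxo-1,16-cyclocleroda-3,13(16),14-trien-18,19-olide | CC(=O)O[C@@H]1C[C@@]23COC(=O)C2=CC[C@H]2c4occc4C(=O)C[C@@](C)([C@@H]1C)[C@]23O | target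

## Step count and risks

Total steps: 10. Longest linear sequence: 9 (steps 1, 2, 4, 5, 6, 7, 8, 9, 10).

The three steps most likely to fail:

Step 5 (ring expansion). The base may simply enolise the ketone α-CH2, or the hindered lactone carbonyl may resist attack. The fallback sets out from 6 and comes back at 7. The nucleophile is made by reduction instead of deprotonation: Wohl–Ziegler bromination of the furan methyl group (NBS, AIBN, PhCF3, 80 °C) gives (3S,4S,5S)-3-{2-[2-(bromomethyl)furan-3-yl]-2-oxoethyl}-5-({[tert-butyl(dimethyl)silyl]oxy}methyl)-3,4-dimethyloxolan-2-one F1. SmI2 (2.2 equiv, THF, −78 °C, NiI2 1 mol %) then performs an intramolecular Barbier-type acyl substitution on the lactone. This gives 7 as its samarium alkoxide, which is acetylated as in step 5 to reach 8.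

Step 8 (cross-electrophile coupling). The β-acetoxy alkyl bromide may be reduced or eliminate at the metal. The fallback sets out from 10 and comes back at 12, with no new isolated compound (F0). It is a tin-free radical chain vinylation: (Me3Si)3SiH and AIBN in benzene at 80 °C with excess 11. The alkyl radical adds to C4 of 11 and the adduct radical expels a bromine atom (radical addition–fragmentation), so no alkyl–metal species is involved.

Step 10 (the proposed cycloaddition). The diene and dienophile are electronically mismatched for the tether-enforced regiochemistry, and two fully substituted carbons must be joined. The fallback sets out from 8 and comes back at 15, using known reaction types only: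

- C-allylation of the activated C8 methylene (allyl bromide, K2CO3, acetone) gives (2S,3S)-1-{[tert-butyl(dimethyl)silyl]oxy}-3-[(6S)-6-methyl-4,7-dioxo-8-(prop-2-en-1-yl)-5,6,7,8-tetrahydro-4H-cyclohepta[b]furan-6-yl]butan-2-yl acetate F2 (C8 epimers, equilibrating).
- Ph3PBr2 gives the corresponding primary bromide, (2S,3S)-1-bromo-3-[(6S)-6-methyl-4,7-dioxo-8-(prop-2-en-1-yl)-5,6,7,8-tetrahydro-4H-cyclohepta[b]furan-6-yl]butan-2-yl acetate F3.
- The nickel coupling of step 8, run with 4-bromofuran-2(5H)-one, gives the 4-alkylbutenolide (2R,3S)-1-(5-oxo-2,5-dihydrofuran-3-yl)-3-[(6S)-6-methyl-4,7-dioxo-8-(prop-2-en-1-yl)-5,6,7,8-tetrahydro-4H-cyclohepta[b]furan-6-yl]butan-2-yl acetate F4.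
- SmI2 (THF, −78 °C) triggers a ketyl–olefin cyclisation of the C10 ketone onto the butenolide β-carbon (oxygen anti to the enolate carbon, so O-10 is syn to C19). The samarium enolate is trapped with formaldehyde to give the ring-B-closed spiro-lactone carrying 10-OH and an α-hydroxymethyl group, F5.
- MsCl/Et3N gives the mesylate F6, and DBU eliminates it to the α-methylene lactone F7.
- Ring-closing metathesis with the second-generation Grubbs catalyst (PhMe, 80 °C) joins the C1 allyl group to the methylene group, closing ring A with the C3=C4 bond to give 15.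

This fallback is longer and its stereocontrol is weaker: only the C1 epimer with the allyl group cis to C4 can close, and the aryl ketone may compete for SmI2.

## Further compounds

F1 | step 5 | (3S,4S,5S)-3-{2-[2-(bromomethyl)furan-3-yl]-2-oxoethyl}-5-({[tert-butyl(dimethyl)silyl]oxy}methyl)-3,4-dimethyloxolan-2-one | O=C1O[C@H](CO[Si](C)(C)C(C)(C)C)[C@@H](C)[C@]1(C)CC(=O)c1ccoc1CBr
F0 | step 8 | none | none
F2 | step 10 | (2S,3S)-1-{[tert-butyl(dimethyl)silyl]oxy}-3-[(6S)-6-methyl-4,7-dioxo-8-(prop-2-en-1-yl)-5,6,7,8-tetrahydro-4H-cyclohepta[b]furan-6-yl]butan-2-yl acetate | CC(=O)O[C@H](CO[Si](C)(C)C(C)(C)C)[C@@H](C)[C@]1(C)CC(=O)c2ccoc2C(CC=C)C1=O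
F3 | step 10 | (2S,3S)-1-bromo-3-[(6S)-6-methyl-4,7-dioxo-8-(prop-2-en-1-yl)-5,6,7,8-tetrahydro-4H-cyclohepta[b]furan-6-yl]butan-2-yl acetate | CC(=O)O[C@H](CBr)[C@@H](C)[C@]1(C)CC(=O)c2ccoc2C(CC=C)C1=O
F4 | step 10 | (2R,3S)-1-(5-oxo-2,5-dihydrofuran-3-yl)-3-[(6S)-6-methyl-4,7-dioxo-8-(prop-2-en-1-yl)-5,6,7,8-tetrahydro-4H-cyclohepta[b]furan-6-yl]butan-2-yl acetate | CC(=O)O[C@H](CC1=CC(=O)OC1)[C@@H](C)[C@]1(C)CC(=O)c2ccoc2C(CC=C)C1=O
F5 | step 10 | ring-B-closed spiro-γ-lactone (C5 spiro, 10-OH, 7-OAc, C1 allyl, C4 hydroxymethyl; clerodane locants) | CC(=O)O[C@@H]1C[C@]2(COC(=O)C2CO)[C@@]3(O)[C@@H](CC=C)c4occc4C(=O)C[C@@]3(C)[C@@H]1C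
F6 | step 10 | methanesulfonate of F5 | CC(=O)O[C@@H]1C[C@]2(COC(=O)C2COS(C)(=O)=O)[C@@]3(O)[C@@H](CC=C)c4occc4C(=O)C[C@@]3(C)[C@@H]1C
F7 | step 10 | α-methylene spiro-γ-lactone (C4=CH2, 10-OH, 7-OAc, C1 allyl; clerodane locants) | CC(=O)O[C@@H]1C[C@]2(COC(=O)C2=C)[C@@]3(O)[C@@H](CC=C)c4occc4C(=O)C[C@@]3(C)[C@@H]1C
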